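**Retrosynthetic overview**

1. Isovalerylshikonin 21 is traced back, by removal of the two peri methoxymethyl acetals and of the isovalerate, to quinone alcohol 18; acylation and deprotection are the last two steps.
2. Key disconnection: the C2–C3 bond of quinone ring B (ring atoms C1, C2, C3, C4, C4a, C8a). C2 and C3 are the α-carbons of the C1 and C4 carbonyls, two donor positions of an ene-1,4-dione, and the side-chain oxygen sits on C1', β to C1=O. The unit C2–C1'–O is therefore written as the oxirane of an α,β-epoxy ketone, which turns C2 into an acceptor for the C3 methyl ketone enolate and carries the C1' stereocentre.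
3. The precursor 15, a 2-acetylphenyl oxiranyl ketone, comes from aryl bromide 11 (from bromohydroquinone) and epoxy aldehyde 6 (Sharpless epoxidation of dienol 4, made from propargyl alcohol and prenyl bromide), joined by aryllithium addition and a double oxidation.
4. Ring order: ring A is purchased; the oxirane (a temporary ring) is made in step 3; ring B is closed last, in step 9, with opening of the oxirane, aromatisation and oxidation to the quinone.

Key step: step 9

Remark on the chemistry: the 5,8-dihydroxy-1,4-naphthoquinone core exists as rapidly equilibrating tautomers, so the side chain drawn on the quinone ring or on the dihydroxybenzene ring describes one compound. Compounds 1, 2, 7, 9 and 19 are taken as commercial.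

**Route**

Step 1
Reactants: 1 prop-2-yn-1-ol; 2 1-bromo-3-methylbut-2-ene
Product: 3 6-methylhept-5-en-2-yn-1-ol
Conditions: CuI (10 mol%), K2CO3, n-Bu4NCl (10 mol%), DMF, rt
Reagents that add atoms: none
Why: Copper-catalysed coupling of the terminal alkyne with the primary allylic bromide at its unsubstituted terminus should give the skipped enyne; no stereocentre is formed.

Step 2
Reactants: 3 6-methylhept-5-en-2-yn-1-ol
Product: 4 (2E)-6-methylhepta-2,5-dien-1-ol
Conditions: LiAlH4, THF, 0 °C → 45 °C; H2O work-up
Reagents that add atoms: none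
Why: Hydroxyl-directed trans-hydroalumination of the propargylic alcohol followed by protonolysis should give the (E)-allylic alcohol, the isolated trisubstituted alkene being inert.

Step 3
Reactants: 4 (2E)-6-methylhepta-2,5-dien-1-ol
Product: 5 [(2R,3R)-3-(3-methylbut-2-en-1-yl)oxiran-2-yl]methanol
Conditions: Ti(O-i-Pr)4 (10 mol%), D-(−)-diethyl tartrate (12 mol%), t-BuOOH, 4 Å molecular sieves, CH2Cl2, −20 °C
Reagents that add atoms: tert-butyl hydroperoxide, CC(C)(C)OO
Why: Sharpless asymmetric epoxidation oxidises only the allylic alcohol alkene, and the D-(−)-tartrate ligand should deliver oxygen to the face that gives the (2R,3R)-epoxide, whose C3 becomes the carbinol centre of the target.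

Step 4
Reactants: 5 [(2R,3R)-3-(3-methylbut-2-en-1-yl)oxiran-2-yl]methanol
Product: 6 (2S,3R)-3-(3-methylbut-2-en-1-yl)oxirane-2-carbaldehyde
Conditions: Dess–Martin periodinane, pyridine, CH2Cl2, 0 °C → rt; used crude
Reagents that add atoms: none
Why: Dess–Martin oxidation of the primary alcohol under buffered conditions should leave the oxirane and the alkene untouched; the C2 descriptor changes from R to S only through the CIP priorities.

Step 5
Reactants: 7 2-bromobenzene-1,4-diol
Product: 8 2-bromo-1,4-bis(methoxymethoxy)benzene
Conditions: NaH, MOMCl, DMF, 0 °C → rt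
Reagents that add atoms: chloromethyl methyl ether (MOMCl), COCCl
Why: Williamson-type O-alkylation of both phenoxides should give the bis-acetal, which directs the later lithiation and is removable with acid.

Step 6
Reactants: 8 2-bromo-1,4-bis(methoxymethoxy)benzene; 9 acetaldehyde
Product: 11 1-[2-bromo-3,6-bis(methoxymethoxy)phenyl]ethan-1-ol (racemic), via aryllithium 10 (not isolated)
Conditions: LiN(i-Pr)2, THF, −78 °C; then 9, −78 °C; aq. NH4Cl
Reagents that add atoms: none
Why: Directed ortho-metalation should remove the most acidic ring proton, the one flanked by bromine and a methoxymethoxy group, and the aryllithium adds to acetaldehyde at −78 °C before it can lose LiBr; the new carbinol centre is racemic and is oxidised away in step 8.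

Step 7
Reactants: 11 1-[2-bromo-3,6-bis(methoxymethoxy)phenyl]ethan-1-ol; 6 (2S,3R)-3-(3-methylbut-2-en-1-yl)oxirane-2-carbaldehyde
Product: 13 1-[2-{hydroxy[(2R,3R)-3-(3-methylbut-2-en-1-yl)oxiran-2-yl]methyl}-3,6-bis(methoxymethoxy)phenyl]ethan-1-ol (mixture of carbinol epimers), via dilithio alkoxide 12 (not isolated)
Conditions: n-BuLi (2.1 equiv), THF, −78 °C; then 6, −78 °C; aq. NH4Cl at −78 °C
Reagents that add atoms: none
Why: Bromine–lithium exchange on the lithium alkoxide of 11 should give an aryllithium that adds to the aldehyde carbonyl much faster than it opens the oxirane; the two carbinol centres form without control and are both removed in step 8, while the oxirane centres are untouched.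

Step 8
Reactants: 13 1-[2-{hydroxy[(2R,3R)-3-(3-methylbut-2-en-1-yl)oxiran-2-yl]methyl}-3,6-bis(methoxymethoxy)phenyl]ethan-1-ol
Product: 15 1-[2-{[(2S,3R)-3-(3-methylbut-2-en-1-yl)oxiran-2-yl]carbonyl}-3,6-bis(methoxymethoxy)phenyl]ethan-1-one, via hydroxy ketone 14 (not isolated)
Conditions: Dess–Martin periodinane (3 equiv), pyridine, CH2Cl2, 0 °C → rt
Reagents that add atoms: none
Why: Double Dess–Martin oxidation of the two benzylic secondary alcohols should give the 1,2-diacylbenzene, the hydroxy ketone (expected to arise first at the less hindered 1-hydroxyethyl group) being oxidised on through its open form; the oxirane centres are not epimerised under these conditions.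

Step 9
Reactants: 15 1-[2-{[(2S,3R)-3-(3-methylbut-2-en-1-yl)oxiran-2-yl]carbonyl}-3,6-bis(methoxymethoxy)phenyl]ethan-1-one
Product: 18 2-[(1R)-1-hydroxy-4-methylpent-3-en-1-yl]-5,8-bis(methoxymethoxy)naphthalene-1,4-dione, via cyclised diketone 16 (not isolated), via hydroquinone 17 (not isolated)
Conditions: KOt-Bu (2.2 equiv), THF/t-BuOH (10:1), −20 → 0 °C, argon; then AcOH (2.2 equiv), Ag2O, 0 °C → rt
Reagents that add atoms: none
Why: Proposed new method: KOt-Bu reversibly deprotonates the acetyl methyl group, the only enolisable position of 15, and the enolate carbon attacks the oxirane carbon α to the neighbouring aryl ketone with inversion (SN2), which closes ring B and gives alkoxide 16; its 1,4-diketone should enolise at once to the aromatic naphthalene-1,4-diol 17, which Ag2O oxidises to the quinone before any acidic work-up can ionise the benzylic alcohol. The closest known reaction types are the intramolecular alkylation of ketone enolates and stabilised carbanions by epoxides (epoxynitrile-type cyclisations), six-membered enolendo alkylations of methyl ketone enolates, and the SN2 opening of α,β-epoxy ketones at the α-carbon by thiolates, azide and halides; the new element is the use of that α-carbon as the acceptor for a ketone enolate. Ring B is closed in the 6-(enolendo)-exo-tet mode, the oxirane being opened in the same event. No stereocentre is created that survives: the ring carbon attacked is inverted but becomes sp2 on aromatisation, whereas the carbinol centre is the oxirane β-carbon set in step 3, whose C–O bond is never broken, so it should arrive unchanged as (R). The step needs attack at the α- and not the β-oxirane carbon (six- against seven-membered ring, and carbonyl activation of the α-position), C- over O-alkylation (the usual outcome of six-membered enolendo closures), and escape from the reversible 5-exo aldol addition of the enolate to the neighbouring ketone, for which equilibrating alkoxide conditions are chosen so that the aldolate drains through the irreversible oxirane opening.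

Step 10
Reactants: 18 2-[(1R)-1-hydroxy-4-methylpent-3-en-1-yl]-5,8-bis(methoxymethoxy)naphthalene-1,4-dione; 19 3-methylbutanoic anhydride
Product: 20 (1R)-1-[5,8-bis(methoxymethoxy)-1,4-dioxo-1,4-dihydronaphthalen-2-yl]-4-methylpent-3-en-1-yl 3-methylbutanoate
Conditions: DMAP (10 mol%), pyridine, CH2Cl2, 0 °C → rt
Reagents that add atoms: none
Why: DMAP-catalysed acylation of the secondary alcohol by the anhydride takes place at oxygen, so the carbinol carbon keeps its (R) configuration, and the quinone and the acetals are inert.

Step 11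
Reactants: 20 (1R)-1-[5,8-bis(methoxymethoxy)-1,4-dioxo-1,4-dihydronaphthalen-2-yl]-4-methylpent-3-en-1-yl 3-methylbutanoate
Product: 21 (1R)-1-(5,8-dihydroxy-1,4-dioxo-1,4-dihydronaphthalen-2-yl)-4-methylpent-3-en-1-yl 3-methylbutanoate (isovalerylshikonin)
Conditions: CF3CO2H/CH2Cl2 (1:10), 0 °C; H2O work-up
Reagents that add atoms: none
Why: Acid-catalysed cleavage of the two peri methoxymethyl acetals, helped by hydrogen bonding of the freed phenols to the quinone carbonyls, should proceed under dilute non-nucleophilic acid that leaves the secondary ester, its stereocentre and the trisubstituted alkene intact.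

**Compound list**

1 | prop-2-yn-1-ol (propargyl alcohol) | C#CCO | starting material
2 | 1-bromo-3-methylbut-2-ene (prenyl bromide) | CC(C)=CCBr | starting material
3 | 6-methylhept-5-en-2-yn-1-ol | CC(C)=CCC#CCO | intermediate
4 | (2E)-6-methylhepta-2,5-dien-1-ol | CC(C)=CC/C=C/CO | intermediate
5 | [(2R,3R)-3-(3-methylbut-2-en-1-yl)oxiran-2-yl]methanol | OC[C@H]1O[C@@H]1CC=C(C)C | intermediate
6 | (2S,3R)-3-(3-methylbut-2-en-1-yl)oxirane-2-carbaldehyde | O=C[C@H]1O[C@@H]1CC=C(C)C | intermediate
7 | 2-bromobenzene-1,4-diol (bromohydroquinone) | Oc1ccc(O)c(Br)c1 | starting material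
8 | 2-bromo-1,4-bis(methoxymethoxy)benzene | COCOc1ccc(OCOC)c(Br)c1 | intermediate
9 | acetaldehyde | CC=O | starting material
10 | [2-bromo-3,6-bis(methoxymethoxy)phenyl]lithium, formed in the flask | [Li]c1c(Br)c(OCOC)ccc1OCOC | intermediate
11 | 1-[2-bromo-3,6-bis(methoxymethoxy)phenyl]ethan-1-ol, racemic | CC(O)c1c(Br)c(OCOC)ccc1OCOC | intermediate
12 | lithium 1-[2-lithio-3,6-bis(methoxymethoxy)phenyl]ethan-1-olate, racemic, formed in the flask | CC(O[Li])c1c([Li])c(OCOC)ccc1OCOC | intermediate
13 | 1-[2-{hydroxy[(2R,3R)-3-(3-methylbut-2-en-1-yl)oxiran-2-yl]methyl}-3,6-bis(methoxymethoxy)phenyl]ethan-1-ol, mixture of epimers at the two carbinol carbons | CC(O)c1c(C(O)[C@H]2O[C@@H]2CC=C(C)C)c(OCOC)ccc1OCOC | intermediate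
14 | 1-[2-{hydroxy[(2R,3R)-3-(3-methylbut-2-en-1-yl)oxiran-2-yl]methyl}-3,6-bis(methoxymethoxy)phenyl]ethan-1-one, carbinol epimers, formed in the flask | CC(=O)c1c(C(O)[C@H]2O[C@@H]2CC=C(C)C)c(OCOC)ccc1OCOC | intermediate
15 | 1-[2-{[(2S,3R)-3-(3-methylbut-2-en-1-yl)oxiran-2-yl]carbonyl}-3,6-bis(methoxymethoxy)phenyl]ethan-1-one | CC(=O)c1c(C(=O)[C@H]2O[C@@H]2CC=C(C)C)c(OCOC)ccc1OCOC | intermediate
16 | (2R)-2-[(1R)-1-hydroxy-4-methylpent-3-en-1-yl]-5,8-bis(methoxymethoxy)-2,3-dihydronaphthalene-1,4-dione, formed in the flask as its potassium alkoxide, neutral form shown | CC(C)=CC[C@@H](O)[C@H]1CC(=O)c2c(OCOC)ccc(OCOC)c2C1=O | intermediate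
17 | 2-[(1R)-1-hydroxy-4-methylpent-3-en-1-yl]-5,8-bis(methoxymethoxy)naphthalene-1,4-diol, formed in the flask as its potassium salt, neutral form shown | CC(C)=CC[C@@H](O)c1cc(O)c2c(OCOC)ccc(OCOC)c2c1O | intermediate
18 | 2-[(1R)-1-hydroxy-4-methylpent-3-en-1-yl]-5,8-bis(methoxymethoxy)naphthalene-1,4-dione | CC(C)=CC[C@@H](O)C1=CC(=O)c2c(OCOC)ccc(OCOC)c2C1=O | intermediate
19 | 3-methylbutanoic anhydride (isovaleric anhydride) | CC(C)CC(=O)OC(=O)CC(C)C | starting material
20 | (1R)-1-[5,8-bis(methoxymethoxy)-1,4-dioxo-1,4-dihydronaphthalen-2-yl]-4-methylpent-3-en-1-yl 3-methylbutanoate | CC(C)=CC[C@@H](OC(=O)CC(C)C)C1=CC(=O)c2c(OCOC)ccc(OCOC)c2C1=O | intermediate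
21 | isovalerylshikonin, (1R)-1-(5,8-dihydroxy-1,4-dioxo-1,4-dihydronaphthalen-2-yl)-4-methylpent-3-en-1-yl 3-methylbutanoate | CC(C)=CC[C@@H](OC(=O)CC(C)C)C1=CC(=O)c2c(O)ccc(O)c2C1=O | target

**Step count and risks**

Total steps: 11. Longest linear sequence: 9 steps (steps 1–4 and 7–11, from propargyl alcohol 1).

Steps most likely to fail:

1. Step 9 (the proposed new method). What may go wrong:
   - the enolate may be diverted to O-alkylation or to the 5-exo aldol adduct, which can dehydrate;
   - the benzo-fused chain may hold the enolate in a poor geometry for C-attack on the oxirane;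
   - the electron-rich hydroquinone may lose its benzylic oxygen before it is oxidised.

   Fallback, by known chemistry that forms the same ring bond: it sets out from epoxy alcohol 5 and bromo alcohol 11 and comes back to the route at quinone alcohol 18. Appel chlorination of 5 (PPh3, CCl4, NaHCO3, reflux) should give (2S,3R)-2-(chloromethyl)-3-(3-methylbut-2-en-1-yl)oxirane F1. Treatment with n-BuLi (3 equiv, THF, −40 °C) should open the oxirane and eliminate HCl, the established conversion of 2,3-epoxy chlorides into propargylic alcohols, to give (3R)-6-methylhept-5-en-1-yn-3-ol F2 with the carbinol centre retained. Alcohol 11 is oxidised with Dess–Martin periodinane to 1-[2-bromo-3,6-bis(methoxymethoxy)phenyl]ethan-1-one F3. Sonogashira coupling of F3 with F2 (Pd(PPh3)2Cl2, CuI, i-Pr2NH, 60 °C) should give 1-{2-[(3R)-3-hydroxy-6-methylhept-5-en-1-yn-1-yl]-3,6-bis(methoxymethoxy)phenyl}ethan-1-one F4. KN(SiMe3)2 (2.2 equiv, THF, −78 → 0 °C) then closes the ring by the known 6-endo-dig attack of the methyl ketone enolate on the ortho alkyne, giving 3-[(1R)-1-hydroxy-4-methylpent-3-en-1-yl]-5,8-bis(methoxymethoxy)naphthalen-1-ol F5. Oxidation of this naphthol with Fremy's salt, (KSO3)2NO, in buffered acetone/H2O should introduce the para oxygen and give 18.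

2. Step 7. What may go wrong:
   - the epoxy aldehyde may oligomerise or hydrate before use;
   - the hindered, doubly ortho-substituted aryllithium may act as a base or attack the oxirane;
   - the oxirane may migrate (Payne-type) in the dialkoxide before the quench.

   Fallback, changing the electrophile class from aldehyde to amide: it sets out from epoxy alcohol 5 (with dilithio alkoxide 12 generated from 11 as in step 7) and comes back at diketone 15. Oxidation of 5 (TEMPO cat., PhI(OAc)2, MeCN/H2O) should give (2S,3R)-3-(3-methylbut-2-en-1-yl)oxirane-2-carboxylic acid F6. Coupling with MeNHOMe·HCl (EDC·HCl, N-methylmorpholine, CH2Cl2) gives the Weinreb amide (2S,3R)-N-methoxy-N-methyl-3-(3-methylbut-2-en-1-yl)oxirane-2-carboxamide F7. Single addition of 12 to F7 at −78 °C should give [2-(1-hydroxyethyl)-3,6-bis(methoxymethoxy)phenyl][(2S,3R)-3-(3-methylbut-2-en-1-yl)oxiran-2-yl]methanone F8. One Dess–Martin oxidation of the remaining carbinol then gives 15.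

3. Step 11. What may go wrong: cleavage of the second peri acetal may need acid strong enough to add to the trisubstituted alkene or to ionise the carbinol C–O bond of the ester.

   Fallback, changing the order of events and the mode of acetal cleavage: it sets out from quinone alcohol 18 and comes back at target 21. Chelation-driven cleavage of both peri acetals with MgBr2·OEt2 (Et2O/CH2Cl2, 0 °C → rt), which needs no protic acid, should give shikonin, 5,8-dihydroxy-2-[(1R)-1-hydroxy-4-methylpent-3-en-1-yl]naphthalene-1,4-dione F9. Selective acylation of its side-chain hydroxyl with 3-methylbutanoic acid (DCC, DMAP cat., CH2Cl2, 0 °C), the chelated peri hydroxyls being far less nucleophilic, then gives 21.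

Further compounds
F1 | step 9 | (2S,3R)-2-(chloromethyl)-3-(3-methylbut-2-en-1-yl)oxirane | ClC[C@H]1O[C@@H]1CC=C(C)C
F2 | step 9 | (3R)-6-methylhept-5-en-1-yn-3-ol | C#C[C@H](O)CC=C(C)C
F3 | step 9 | 1-[2-bromo-3,6-bis(methoxymethoxy)phenyl]ethan-1-one | CC(=O)c1c(Br)c(OCOC)ccc1OCOC
F4 | step 9 | 1-{2-[(3R)-3-hydroxy-6-methylhept-5-en-1-yn-1-yl]-3,6-bis(methoxymethoxy)phenyl}ethan-1-one | CC(=O)c1c(C#C[C@H](O)CC=C(C)C)c(OCOC)ccc1OCOC
F5 | step 9 | 3-[(1R)-1-hydroxy-4-methylpent-3-en-1-yl]-5,8-bis(methoxymethoxy)naphthalen-1-ol | CC(C)=CC[C@@H](O)c1cc(O)c2c(OCOC)ccc(OCOC)c2c1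
F6 | step 7 | (2S,3R)-3-(3-methylbut-2-en-1-yl)oxirane-2-carboxylic acid | OC(=O)[C@H]1O[C@@H]1CC=C(C)C
F7 | step 7 | (2S,3R)-N-methoxy-N-methyl-3-(3-methylbut-2-en-1-yl)oxirane-2-carboxamide | CON(C)C(=O)[C@H]1O[C@@H]1CC=C(C)C
F8 | step 7 | [2-(1-hydroxyethyl)-3,6-bis(methoxymethoxy)phenyl][(2S,3R)-3-(3-methylbut-2-en-1-yl)oxiran-2-yl]methanone | CC(O)c1c(C(=O)[C@H]2O[C@@H]2CC=C(C)C)c(OCOC)ccc1OCOC
F9 | step 11 | shikonin, 5,8-dihydroxy-2-[(1R)-1-hydroxy-4-methylpent-3-en-1-yl]naphthalene-1,4-dione | CC(C)=CC[C@@H](O)C1=CC(=O)c2c(O)ccc(O)c2C1=O
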